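**Retrosynthetic overview**
Numbering: 14-membered carbocycle C1 (CH bearing acrylate carbon C15, with methylene C17 and carbonyl C16), C2, C3 (carbinol), C4=C5, C6, C7=C8 (methyls C18 on C4, C19 on C8), C9, C10, C11 (OAc), C12 (methyl C20, lactone O), C13, C14.
Feature: the arc C3-C2-C1-C14-C13-C12 (C15-C17 branch on C1, C20 on C12, oxygen on C3 and on C12) is the six-membered ring of (R)-carvone with one oxygen inserted into the C3-C12 bond, and the C4-C8 skipped diene is symmetric about C6.
Disconnections: lactone C16(=O)-O(C12) by acylation of the tertiary hydroxyl (last); C3-C4 by Nozaki-Hiyama-Kishi macrocyclisation; C8-C9 by conjugate addition of a symmetric (2E,5E)-2,6-diiodohepta-2,5-diene linchpin to a C11 vinyl ketone; C11-C12 by reductive aldol of carvone with acrolein.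
Ring order: carvone ring, then Baeyer-Villiger ring expansion to the oxepan-2-one (sets C12-O), then opening to the C3 aldehyde, then the 14-membered carbocycle (C3-C4), then the alpha-methylene seven-membered lactone; the C11 and C3 carbinols come from two CBS reductions.
Key step: step 2

Remark: the overview numbering is used throughout (C1, C11, C12 are R, S, R in every compound that carries them). Of the isopropenyl group of carvone, the terminal CH2 carbon becomes C16 (oxirane CH2, then CH2O, then the lactone carbonyl) and the methyl carbon becomes the C17 methylene. Epimer mixtures at C11 (4-7 is trigonal from 7 on; mixture in 4-6), at oxirane carbon C15 (5-7, 15-18) and at C3 (21, 22) are carried on because each centre is later made trigonal.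

**Step 1**
Reactants: 1 (R)-(-)-carvone; 2 acrolein
Product: 4 (2R,5R)-2-(1-hydroxyprop-2-en-1-yl)-2-methyl-5-(prop-1-en-2-yl)cyclohexan-1-one (both C11 epimers), via lithium (5R)-2-methyl-5-(prop-1-en-2-yl)cyclohex-1-en-1-olate 3 (not isolated)
Conditions: L-Selectride (1.05 equiv), THF, -78 °C; then 2 (1.5 equiv), -78 °C, 15 min; AcOH/THF quench at -78 °C
Reagents that add atoms: L-Selectride, [Li+].CCC(C)[BH-](C(C)CC)C(C)CC (supplies the lithium of 3; only its hydride reaches 4)
Why: Reductive aldol reaction: L-Selectride adds hydride 1,4 to the enone and the regiodefined tetrasubstituted lithium enolate adds 1,2 to acrolein at -78 °C, axial attack on the half-chair that keeps the isopropenyl group pseudo-equatorial placing the new C11-C12 bond cis to that group and so setting quaternary C12, while the C11 carbinol forms as a mixture that step 3 removes.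

**Step 2**
Reactants: 4 aldol adduct
Product: 6 (4R,7R)-7-(1-hydroxyprop-2-en-1-yl)-7-methyl-4-(2-methyloxiran-2-yl)oxepan-2-one, via (2R,5R)-2-(1-hydroxyprop-2-en-1-yl)-2-methyl-5-(2-methyloxiran-2-yl)cyclohexan-1-one 5 (not isolated)
Conditions: mCPBA (2.4 equiv), NaHCO3, CH2Cl2, 0 °C to rt
Reagents that add atoms: mCPBA, OOC(=O)c1cccc(Cl)c1 (two oxygen atoms)
Why: Baeyer-Villiger oxidation with concurrent Prilezhaev epoxidation: the peracid first transfers oxygen in concerted fashion to the electron-rich 1,1-disubstituted isopropenyl olefin, then adds to the C3 carbonyl to give the Criegee adduct, in which the antiperiplanar, fully substituted C12 shifts from carbon to oxygen as m-chlorobenzoate leaves. The closest known reaction is the peracid oxidation of dihydrocarvone-type 2-substituted 5-isopropenylcyclohexanones to epoxy seven-membered lactones. The oxepan-2-one arises by ring expansion through this 1,2-shift (oxygen inserted into C3-C12, giving new C12-O and O-C3 bonds), not by a new cyclisation, and the oxirane closes by concerted oxygen transfer across the isopropenyl C=C, between C15 and the terminal CH2 carbon that later becomes C16. The new C12-O stereocentre is controlled by the aldol-made quaternary carbon, which migrates with retention and so becomes the (12R) tertiary C-O centre, whereas the oxirane carbon C15 is uncontrolled and is erased in step 8. The step needs C12 and not C2 to migrate and the vinyl group to survive: C12 is the only fully substituted alpha-carbon and thus the better migrating group, the monosubstituted vinyl group next to the carbinol is far less nucleophilic toward peracid than the isopropenyl group, and bicarbonate keeps the acid by-product from opening the oxirane.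

**Step 3**
Reactants: 6 epoxy oxepanone carbinol
Product: 7 (4R,7R)-7-methyl-4-(2-methyloxiran-2-yl)-7-(prop-2-enoyl)oxepan-2-one (C11 vinyl ketone)
Conditions: Dess-Martin periodinane (1.3 equiv), NaHCO3, CH2Cl2, 0 °C to rt; used at once
Reagents that add atoms: none
Why: Dess-Martin oxidation of the secondary allylic carbinol under bicarbonate buffering is neutral enough to spare the lactone and the oxirane and converges both C11 epimers on one vinyl ketone, which is used at once because alpha-acyloxy vinyl ketones polymerise readily.

**Step 4**
Reactants: 8 1-bromobut-2-yne; 9 prop-1-ynylmagnesium bromide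
Product: 10 hepta-2,5-diyne
Conditions: CuCl (5 mol %), THF, 0 °C to rt; neutral work-up, used promptly
Reagents that add atoms: none
Why: Copper(I)-catalysed coupling of an alkynyl Grignard reagent with a primary propargylic bromide (direct displacement via the alkynylcopper species) is the standard entry to skipped 1,4-diynes and creates no stereo-element.

**Step 5**
Reactants: 10 hepta-2,5-diyne
Product: 12 (2E,5E)-2,6-diiodohepta-2,5-diene, via (2E,5E)-hepta-2,5-diene-2,6-diylbis[chlorobis(cyclopentadienyl)zirconium] 11 (not isolated)
Conditions: Cp2Zr(H)Cl (2.4 equiv), THF, rt to 45 °C, dark; then I2 (2.4 equiv), THF, 0 °C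
Reagents that add atoms: Schwartz reagent, [H][Zr](Cl)(C1C=CC=C1)C1C=CC=C1 (zirconium of 11 only); iodine, II
Why: Hydrozirconation-iodination: the Zr-H bond adds syn across each alkyne, the slight excess of hydride lets the regioisomeric alkenylzirconium species equilibrate toward zirconium on the less hindered methyl-bearing carbon, and iodinolysis of the C-Zr bond with retention should give the E,E-diiodide with iodine trans to the central CH2, minor regioisomers being removed by chromatography.

**Step 6**
Reactants: 7 C11 vinyl ketone; 12 (2E,5E)-2,6-diiodohepta-2,5-diene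
Product: 16 (4R,7R)-7-[(4E,7E)-8-iodo-4-methylnona-4,7-dienoyl]-7-methyl-4-(2-methyloxiran-2-yl)oxepan-2-one, via 6-iodohepta-2,5-dien-2-yllithium 13 (not isolated), via 6-iodohepta-2,5-dien-2-ylcopper(I) 14 (not isolated), via trimethylsilyl enol ether 15 (not isolated)
Conditions: 12 (3 equiv), t-BuLi (2.4 equiv), Et2O, -78 °C; CuI (1.2 equiv), THF, -78 to -40 °C; then 7 (1 equiv), TMSCl (3 equiv), -78 °C; 0.5 M aq. citric acid, THF, 0 °C, 10 min; excess 12 recovered
Reagents that add atoms: tert-butyllithium, [Li]C(C)(C)C (lithium of 13 only); copper(I) iodide, [Cu]I (copper of 14 only); chlorotrimethylsilane, C[Si](C)(C)Cl (silyl group of 15 only)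
Why: Organocopper conjugate addition: iodine-lithium exchange at one terminus of the excess symmetric diiodide and transmetalation to copper proceed with retention of the olefin geometry, and the soft alkenylcopper reagent adds 1,4 to the very reactive vinyl ketone under TMSCl activation in preference to the lactone, oxirane and remaining vinyl iodide, the C10=C11 silyl enol ether then being hydrolysed under mild acid; this forms C8-C9 and no stereocentre.

**Step 7**
Reactants: 16 C11 ketone
Product: 17 (4R,7R)-7-[(1S,4E,7E)-1-hydroxy-8-iodo-4-methylnona-4,7-dien-1-yl]-7-methyl-4-(2-methyloxiran-2-yl)oxepan-2-one ((11S)-carbinol)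
Conditions: (R)-2-methyl-CBS-oxazaborolidine (0.5 equiv), catecholborane (2 equiv), toluene/CH2Cl2, -78 °C
Reagents that add atoms: none
Why: Corey-Bakshi-Shibata reduction: the ketone coordinates to the oxazaborolidine boron anti to the fully substituted C12 (large group) so that the catalyst-bound catecholborane delivers hydride to the face that gives the (11S)-carbinol, and at -78 °C this reagent leaves the lactone, the oxirane and the vinyl iodide untouched.

**Step 8**
Reactants: 17 (11S)-carbinol
Product: 19 (4R,7R)-4-[3-(tert-butyldimethylsilyloxy)prop-1-en-2-yl]-7-[(1S,4E,7E)-1-(tert-butyldimethylsilyloxy)-8-iodo-4-methylnona-4,7-dien-1-yl]-7-methyloxepan-2-one, via oxirane-containing C11 tert-butyldimethylsilyl ether 18 (not isolated)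
Conditions: TBSOTf (3 equiv), 2,6-lutidine (5 equiv), CH2Cl2, -78 to 0 °C; then DBU (5 equiv), 0 °C to rt
Reagents that add atoms: tert-butyldimethylsilyl triflate, CC(C)(C)[Si](C)(C)OS(=O)(=O)C(F)(F)F
Why: Silyl triflate/amidine isomerisation of an epoxide to an allylic silyl ether: after silylation of C11-OH, a second equivalent of TBSOTf activates the oxirane oxygen, the C15-O bond opens at the tertiary carbon and DBU removes a proton from the unhindered methyl group (C17), which restores the C15=C17 methylene, leaves C16 as a primary silyl ether and erases the C15 epimer mixture.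

**Step 9**
Reactants: 19 bis-silyl ether lactone
Product: 20 seco C3 aldehyde: (1R,11S,12R) open chain with C3 aldehyde, free tertiary C12 hydroxyl, OTBS on C11 and C16, C15=C17 methylene and the (4E,7E) C4 vinyl iodide
Conditions: DIBAL (1.1 equiv), CH2Cl2, -78 °C; Rochelle salt work-up
Reagents that add atoms: none
Why: DIBAL half-reduction: at -78 °C the aluminium hemiacetal of the lactone survives until work-up, and the resulting seven-membered lactol of a tertiary alcohol should exist essentially as the open hydroxy aldehyde, the silyl ethers and vinyl iodide being inert.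

**Step 10**
Reactants: 20 seco aldehyde
Product: 21 14-membered carbocycle: (1R,11S,12R,4E,7E) with C3-OH (both epimers), C12-OH, OTBS on C11 and C16
Conditions: CrCl2 (10 equiv), NiCl2 (0.1 equiv), DMSO/THF, rt, slow addition of 20 to a final 2 mM
Reagents that add atoms: none
Why: Nozaki-Hiyama-Kishi reaction: nickel-catalysed activation of the C4-I bond and transmetalation give an alkenylchromium(III) species with retained E geometry that adds chemoselectively to the C3 aldehyde in the presence of the free tertiary hydroxyl, high dilution favouring closure of the 14-membered ring at C3-C4; the C3 carbinol forms as an epimer mixture that step 12 removes.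

**Step 11**
Reactants: 21 macrocyclic bis-silyl ether
Product: 22 macrocyclic tetraol (C3-OH, C11-OH, C12-OH, C16-OH)
Conditions: TBAF (4 equiv), THF, 0 °C to rt
Reagents that add atoms: none
Why: Fluoride-mediated desilylation, driven by the strong Si-F bond, removes both TBS ethers without touching the skipped diene or the allylic carbinols.

**Step 12**
Reactants: 22 tetraol
Product: 23 macrocyclic C3 enone carrying the C16 enal, with C11-OH and C12-OH free
Conditions: activated MnO2 (30 equiv), CH2Cl2, rt
Reagents that add atoms: none
Why: Manganese dioxide oxidation is selective for allylic alcohols, so C3 becomes the enone (both C3 epimers converge) and C16 the alpha-methylene aldehyde while the saturated C11 and C12 hydroxyls are untouched.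

**Step 13**
Reactants: 23 keto enal diol
Product: 24 C11 acetate of 23 (C3 enone, C16 enal, free C12-OH)
Conditions: Ac2O (1.5 equiv), pyridine, DMAP (0.1 equiv), CH2Cl2, 0 °C
Reagents that add atoms: acetic anhydride, CC(=O)OC(C)=O
Why: Acylation with acetic anhydride/pyridine and catalytic DMAP takes the only remaining secondary hydroxyl (C11), the tertiary C12 hydroxyl being too hindered to react at 0 °C, and no stereocentre is touched.

**Step 14**
Reactants: 24 enal acetate
Product: 25 macrocyclic C3 enone with C16 carboxylic acid, C11 acetate and free C12-OH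
Conditions: NaClO2, NaH2PO4, 2-methyl-2-butene, t-BuOH/H2O, 0 °C to rt
Reagents that add atoms: sodium chlorite, [Na+].[O-]Cl=O (one oxygen atom)
Why: Pinnick (chlorite) oxidation converts the enal into the acrylic acid without isomerising or chlorinating the olefins, 2-methyl-2-butene scavenging the hypochlorous acid formed.

**Step 15**
Reactants: 25 seco acid
Product: 26 3-oxo precursor: the target skeleton with the alpha-methylene seven-membered lactone closed and C3 as the enone
Conditions: 2-methyl-6-nitrobenzoic anhydride (1.5 equiv), DMAP (4 equiv), CH2Cl2, rt to 40 °C, slow addition of 25 to a final 2 mM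
Reagents that add atoms: none
Why: Shiina lactonisation: the acid is activated as a mixed anhydride and transferred through the acylpyridinium ion to the C12 hydroxyl, the only free hydroxyl left (C3 is a ketone, so no six-membered lactone can form, and C11 is acetylated), slow addition at high dilution favouring closure of the seven-membered alpha-methylene lactone; no stereocentre is formed.

**Step 16**
Reactants: 26 3-oxo lactone
Product: 27 target
Conditions: (S)-2-methyl-CBS-oxazaborolidine (1 equiv), catecholborane (1.5 equiv), toluene, -78 °C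
Reagents that add atoms: none
Why: Corey-Bakshi-Shibata reduction: the alpha-methyl-substituted alkenyl carbon C4 acts as the large group and the C2 methylene as the small one, so the (S)-catalyst should direct 1,2-hydride delivery to the face that gives the (3R)-allylic alcohol, and catecholborane at -78 °C reduces neither the lactone, the acetate nor the alpha-methylene ester.

**Compound list**
1 | (R)-(-)-carvone | CC1=CC[C@H](CC1=O)C(C)=C | starting material
2 | acrolein | C=CC=O | starting material
3 | lithium (5R)-2-methyl-5-(prop-1-en-2-yl)cyclohex-1-en-1-olate | CC1=C(O[Li])C[C@@H](CC1)C(C)=C | intermediate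
4 | (2R,5R)-2-(1-hydroxyprop-2-en-1-yl)-2-methyl-5-(prop-1-en-2-yl)cyclohexan-1-one, hydroxyallyl cis to isopropenyl, C11 epimers | O=C1C[C@H](C(C)=C)CC[C@]1(C)C(O)C=C | intermediate
5 | (2R,5R)-2-(1-hydroxyprop-2-en-1-yl)-2-methyl-5-(2-methyloxiran-2-yl)cyclohexan-1-one, C11 and C15 epimers | O=C1C[C@H](C2(C)CO2)CC[C@]1(C)C(O)C=C | intermediate
6 | (4R,7R)-7-(1-hydroxyprop-2-en-1-yl)-7-methyl-4-(2-methyloxiran-2-yl)oxepan-2-one (acyl carbon C3, ring oxygen on C12), C11 and C15 epimers | O=C1C[C@H](C2(C)CO2)CC[C@](C)(C(O)C=C)O1 | intermediate
7 | (4R,7R)-7-methyl-4-(2-methyloxiran-2-yl)-7-(prop-2-enoyl)oxepan-2-one, C15 epimers | O=C1C[C@H](C2(C)CO2)CC[C@](C)(C(=O)C=C)O1 | intermediate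
8 | 1-bromobut-2-yne | CC#CCBr | starting material
9 | prop-1-ynylmagnesium bromide | CC#C[Mg]Br | starting material
10 | hepta-2,5-diyne | CC#CCC#CC | intermediate
11 | (2E,5E)-hepta-2,5-diene-2,6-diylbis[chlorobis(cyclopentadienyl)zirconium] (Cp drawn sigma-bonded) | Cl[Zr](C1C=CC=C1)(C1C=CC=C1)/C(C)=C/C/C=C(\C)[Zr](Cl)(C1C=CC=C1)C1C=CC=C1 | intermediate
12 | (2E,5E)-2,6-diiodohepta-2,5-diene | I/C(C)=C/C/C=C(\C)I | intermediate
13 | 6-iodohepta-2,5-dien-2-yllithium, mono-lithio derivative of 12 (lithium trans to the central CH2, geometry of 12 retained) | [Li]/C(C)=C/C/C=C(\C)I | intermediate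
14 | 6-iodohepta-2,5-dien-2-ylcopper(I), alkenylcopper reagent from 13 | [Cu]/C(C)=C/C/C=C(\C)I | intermediate
15 | C10=C11 trimethylsilyl enol ether of 16 | O=C1C[C@H](C2(C)CO2)CC[C@](C)(C(O[Si](C)(C)C)=CC/C(C)=C/C/C=C(\C)I)O1 | intermediate
16 | (4R,7R)-7-[(4E,7E)-8-iodo-4-methylnona-4,7-dienoyl]-7-methyl-4-(2-methyloxiran-2-yl)oxepan-2-one | O=C1C[C@H](C2(C)CO2)CC[C@](C)(C(=O)CC/C(C)=C/C/C=C(\C)I)O1 | intermediate
17 | (4R,7R)-7-[(1S,4E,7E)-1-hydroxy-8-iodo-4-methylnona-4,7-dien-1-yl]-7-methyl-4-(2-methyloxiran-2-yl)oxepan-2-one | O=C1C[C@H](C2(C)CO2)CC[C@](C)([C@@H](O)CC/C(C)=C/C/C=C(\C)I)O1 | intermediate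
18 | C11 tert-butyldimethylsilyl ether of 17, oxirane intact | O=C1C[C@H](C2(C)CO2)CC[C@](C)([C@@H](O[Si](C)(C)C(C)(C)C)CC/C(C)=C/C/C=C(\C)I)O1 | intermediate
19 | bis-silyl ether lactone, (11S)-OTBS and C16 allylic OTBS | O=C1C[C@H](C(=C)CO[Si](C)(C)C(C)(C)C)CC[C@](C)([C@@H](O[Si](C)(C)C(C)(C)C)CC/C(C)=C/C/C=C(\C)I)O1 | intermediate
20 | seco C3 aldehyde with free C12-OH and C4 vinyl iodide | O=CC[C@H](C(=C)CO[Si](C)(C)C(C)(C)C)CC[C@@](C)(O)[C@@H](O[Si](C)(C)C(C)(C)C)CC/C(C)=C/C/C=C(\C)I | intermediate
21 | 14-membered carbocycle, C3-OH epimers, C12-OH, two OTBS | OC1C[C@H](C(=C)CO[Si](C)(C)C(C)(C)C)CC[C@@](C)(O)[C@@H](O[Si](C)(C)C(C)(C)C)CC/C(C)=C/C/C=C1\C | intermediate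
22 | macrocyclic tetraol, C3-OH epimers | OC1C[C@H](C(=C)CO)CC[C@@](C)(O)[C@@H](O)CC/C(C)=C/C/C=C1\C | intermediate
23 | macrocyclic C3 enone, C16 enal, C11/C12 diol | O=C1C[C@H](C(=C)C=O)CC[C@@](C)(O)[C@@H](O)CC/C(C)=C/C/C=C1\C | intermediate
24 | C11 acetate of 23 | O=C1C[C@H](C(=C)C=O)CC[C@@](C)(O)[C@@H](OC(C)=O)CC/C(C)=C/C/C=C1\C | intermediate
25 | macrocyclic C3 enone, C16 acid, C11 acetate, free C12-OH | O=C1C[C@H](C(=C)C(=O)O)CC[C@@](C)(O)[C@@H](OC(C)=O)CC/C(C)=C/C/C=C1\C | intermediate
26 | 3-oxo lactone | C=C1C(=O)O[C@]2(C)CC[C@@H]1CC(=O)/C(C)=C/C/C=C(\C)CC[C@@H]2OC(C)=O | intermediate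
27 | target | C=C1C(=O)O[C@]2(C)CC[C@@H]1C[C@@H](O)/C(C)=C/C/C=C(\C)CC[C@@H]2OC(C)=O | target

**Step count and risks**
Total: 16 steps. Longest linear sequence: 14 steps from (R)-carvone (steps 1-3 and 6-16); the linchpin branch is 2 steps (steps 4-5).

Steps most likely to fail:

1. Step 15 (lactonisation). Acyl transfer to the hindered tertiary C12 hydroxyl may be slower than intermolecular esterification, and prolonged exposure to DMAP may move the C7=C8 olefin into conjugation through deprotonation at the doubly activated C6. Fallback: set out from enal acetate 24, where the C12 hydroxyl and the C16 aldehyde are in equilibrium with the seven-membered lactol F1. This lactol is oxidised as it forms with catalytic TEMPO and PhI(OAc)2 in CH2Cl2 at rt, so the ring is closed by hemiacetal formation and oxidation and not by acyl substitution. The fallback comes back to the route at 26.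

2. Step 6 (conjugate addition). Statistical double iodine-lithium exchange may lead to twofold addition, and the alpha-acyloxy vinyl ketone may polymerise or undergo electron-transfer reduction before the copper reagent adds. Fallback: set out from carbinol 6 and form C8-C9 by cross-coupling instead. Silylation (TESCl, imidazole, DMF) should give the triethylsilyl ether F2. Hydroboration of its vinyl group with 9-BBN in THF gives the primary B-alkyl-9-BBN borane F3, used in the flask. B-alkyl Suzuki-Miyaura coupling with excess 12 (Pd(dppf)Cl2, AsPh3, Cs2CO3, DMF/THF/H2O, rt) gives the coupled silyl ether F4 with the olefin geometry retained. Desilylation (TBAF/AcOH, THF, 0 °C) gives the coupled C11 alcohol F5 as an epimer mixture, and Dess-Martin oxidation comes back to the route at 16.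

3. Step 8 (epoxide to allylic silyl ether). Proton loss may occur from C1 instead of the methyl group, giving the tetrasubstituted olefin, and the lactone carbonyl may capture the developing C15 cation, or a hydride shift may give the aldehyde. Fallback: set out from 17 and open the oxirane homolytically with Cp2TiCl (from Cp2TiCl2 and Mn dust, THF, rt). The tertiary C15 radical is trapped by a second titanium(III) and loses a hydrogen from the methyl group, which should give the allylic diol F6. Twofold silylation (TBSOTf, 2,6-lutidine, CH2Cl2, -78 to 0 °C) comes back to the route at 19.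

**Further compounds**
F1 | step 15 | seven-membered lactol of 24 (C16 hemiacetal to C12-O) | C=C1C(O)O[C@]2(C)CC[C@@H]1CC(=O)/C(C)=C/C/C=C(\C)CC[C@@H]2OC(C)=O
F2 | step 6 | C11 triethylsilyl ether of 6 | O=C1C[C@H](C2(C)CO2)CC[C@](C)(C(O[Si](CC)(CC)CC)C=C)O1
F3 | step 6 | B-alkyl-9-BBN borane from F2 (boron on C9) | O=C1C[C@H](C2(C)CO2)CC[C@](C)(C(O[Si](CC)(CC)CC)CCB2C3CCCC2CCC3)O1
F4 | step 6 | coupled C11 triethylsilyl ether with the C4-C10 chain and C4 vinyl iodide | O=C1C[C@H](C2(C)CO2)CC[C@](C)(C(O[Si](CC)(CC)CC)CC/C(C)=C/C/C=C(\C)I)O1
F5 | step 6 | coupled C11 alcohol, C11 epimers | O=C1C[C@H](C2(C)CO2)CC[C@](C)(C(O)CC/C(C)=C/C/C=C(\C)I)O1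
F6 | step 8 | allylic diol (C11-OH, C16-OH, C15=C17 methylene) | O=C1C[C@H](C(=C)CO)CC[C@](C)([C@@H](O)CC/C(C)=C/C/C=C(\C)I)O1
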